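**Plan**

- Retrosynthetic cuts: the ester bond between the C3 carboxyl and O5 of shikimate; the acrylate C=C (Wittig) together with the C3 oxidation level, which folds C4–CH= and C3–CH2O into a six-membered lactone; ring A at C3a–C4 and C5–C6 (Diels–Alder, then aromatisation); the diene bond C7a–C7 (Stille); the C2–C3 bond (aldol).
- Forward order: an aldol joins the aryl carbinol carbon C2 to C3; the cis γ-lactone becomes the 2,3-dihydrofuran (ring B: O1, C2, C3, C3a, C7a); a tethered propiolate then builds ring A and a temporary lactone in one flask; lactone opening gives the E acrylate and the C3 carbinol, which is oxidised, esterified with protected shikimate and deprotected.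
- Enabling feature: C4 of ring A is peri to C3, so C3–CH2–O–C(=O)–C4 is a six-membered lactone; the C7 oxygen and O1 on C7a are the 2- and 3-oxygens of a diene C6=C7–C7a=C3a, which is simply a 5-(1-silyloxyvinyl)-2,3-dihydrofuran.
- Stereochemistry: an auxiliary-controlled anti aldol sets C2 and C3 (cis after lactonisation); C3 stays a non-epimerisable carbinol carbon until ring A exists; the shikimate stereocentres come from the chiral pool; the stabilised ylide gives the E alkene.

Key step: step 12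

Remark: the target is read as the 2,3-cis (2S,3R) dihydrobenzofuran acid esterified at O5 of natural shikimic acid; benzofuran numbering (O1, C2, C3, C3a, C4 to C7, C7a) is used for ring positions, TBS = tert-butyldimethylsilyl, TES = triethylsilyl, TBSO/TESO = the corresponding silyloxy groups.

**Route**

Step 1
Reactants: 1 3,4-dihydroxybenzaldehyde
Product: 2 3,4-bis(TBSO)benzaldehyde
Conditions: TBSCl (2.3 equiv), imidazole, DMF, 23 °C
Reagents that add atoms: tert-butyldimethylsilyl chloride, CC(C)(C)[Si](C)(C)Cl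
Why: Imidazole-promoted silyl ether formation masks both phenols for the basic and organometallic steps that follow.

Step 2
Reactants: 3 (S)-4-benzyloxazolidin-2-one; 4 pent-4-enoyl chloride
Product: 5 (S)-4-benzyl-3-(pent-4-enoyl)oxazolidin-2-one
Conditions: n-BuLi, THF, −78 °C; then 4, −78 → 0 °C
Reagents that add atoms: none
Why: N-Acylation of the lithiated oxazolidinone with an acid chloride is the standard entry to such imides.

Step 3
Reactants: 5 (S)-4-benzyl-3-(pent-4-enoyl)oxazolidin-2-one; 2 3,4-bis(TBSO)benzaldehyde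
Product: 7 (S)-4-benzyl-3-[(2R)-2-[(S)-[3,4-bis(TBSO)phenyl](hydroxy)methyl]pent-4-enoyl]oxazolidin-2-one, via aldol trimethylsilyl ether 6 (not isolated)
Conditions: MgCl2 (0.2 equiv), Et3N, TMSCl, EtOAc, 23 °C; then TFA (cat.), MeOH, 0 °C
Reagents that add atoms: chlorotrimethylsilane, C[Si](C)(C)Cl (its silyl group is carried by 6 only and is lost again in 7)
Why: In this magnesium halide catalysed direct anti aldol reaction of an N-acyloxazolidinone with a non-enolisable aryl aldehyde, made irreversible by silylation, the chelated Z magnesium enolate should be attacked on the face away from the benzyl group through a boat-like transition state, setting the acyl C2 as R and the carbinol carbon as S (anti), and brief acid methanolysis frees the alcohol.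

Step 4
Reactants: 7 anti aldol imide
Product: 8 (1S,2S)-1-[3,4-bis(TBSO)phenyl]-2-(prop-2-enyl)propane-1,3-diol
Conditions: LiBH4, H2O (1 equiv), Et2O, 0 °C; aq NH4Cl
Reagents that add atoms: none
Why: Borohydride reduction of the imide carbonyl (reductive auxiliary removal) gives the 1,3-diol and returns the oxazolidinone without touching either stereocentre.

Step 5
Reactants: 8 diol
Product: 9 (1S,2S)-1-[3,4-bis(TBSO)phenyl]-2-(TESO-methyl)pent-4-en-1-ol
Conditions: TESCl (1.05 equiv), imidazole, CH2Cl2, −78 °C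
Reagents that add atoms: chlorotriethylsilane, CC[Si](Cl)(CC)CC
Why: Kinetically selective silylation of the primary over the hindered secondary benzylic alcohol leaves the benzylic oxygen free to become O1.

Step 6
Reactants: 9 mono-TES ether
Product: 10 (4S,5S)-5-[3,4-bis(TBSO)phenyl]-4-(TESO-methyl)oxolan-2-ol (anomer mixture)
Conditions: O3 (titrated, stopped at alkene consumption), CH2Cl2, −78 °C; PPh3, −78 → 23 °C
Reagents that add atoms: ozone, [O-][O+]=O
Why: Ozonolysis with reductive work-up cleaves the terminal alkene much faster than the silylated arene, and the 4-hydroxy aldehyde closes to the only possible five-membered lactol now that the primary oxygen is silylated.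

Step 7
Reactants: 10 lactol
Product: 11 (4S,5S)-5-[3,4-bis(TBSO)phenyl]-4-(TESO-methyl)oxolan-2-one (cis lactone)
Conditions: TEMPO (0.1 equiv), PhI(OAc)2, CH2Cl2, 23 °C
Reagents that add atoms: none
Why: Oxoammonium (TEMPO) oxidation of a lactol to the lactone is mild towards the silyl ethers and does not involve C4 or C5 of the cis lactone.

Step 8
Reactants: 11 cis lactone
Product: 12 (2S,3S)-2-[3,4-bis(TBSO)phenyl]-3-(TESO-methyl)-2,3-dihydrofuran-5-yl diphenyl phosphate
Conditions: KN(SiMe3)2, (PhO)2P(O)Cl, HMPA, THF, −78 °C (base added to lactone and chlorophosphate)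
Reagents that add atoms: diphenyl chlorophosphate, O=P(Cl)(Oc1ccccc1)Oc1ccccc1
Why: O-Phosphorylation of the lactone enolate gives the cyclic ketene acetal phosphate, an established electrophile for palladium-catalysed coupling, and neither stereocentre is alpha to the carbonyl.

Step 9
Reactants: 12 ketene acetal phosphate
Product: 15 1-[(4S,5S)-5-[3,4-bis(TBSO)phenyl]-4-(hydroxymethyl)-4,5-dihydrofuran-2-yl]ethanone, via ethoxyvinyl dihydrofuran 13 (not isolated), via triethylsilyl ketone 14 (not isolated)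
Conditions: CH2=C(OEt)SnBu3, Pd(PPh3)4 (5 mol %), LiCl, THF, 65 °C; then 0.5 M aq HCl, THF, 0 → 23 °C
Reagents that add atoms: tributyl(1-ethoxyvinyl)stannane, CCCC[Sn](CCCC)(CCCC)C(=C)OCC; water, O
Why: Stille coupling of the ketene acetal phosphate (oxidative addition into the C–O bond, LiCl-assisted transmetalation, reductive elimination) forms C7a–C7, and dilute acid then hydrolyses the acyclic enol ether to the methyl ketone and removes the TES ether while the aryl silyl ethers and the deactivated ring enol ether should survive.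

Step 10
Reactants: 15 hydroxy ketone; 16 propiolic acid
Product: 17 [(2S,3S)-5-acetyl-2-[3,4-bis(TBSO)phenyl]-2,3-dihydrofuran-3-yl]methyl prop-2-ynoate
Conditions: DCC, DMAP (5 mol %), CH2Cl2, −20 → 0 °C
Reagents that add atoms: none
Why: Steglich esterification at low temperature with only catalytic DMAP acylates the primary alcohol before the amine can add to the propiolate.

Step 11
Reactants: 17 keto propiolate
Product: 18 [(2S,3S)-2-[3,4-bis(TBSO)phenyl]-5-[1-(TBSO)ethenyl]-2,3-dihydrofuran-3-yl]methyl prop-2-ynoate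
Conditions: TBSOTf, iPr2NEt, CH2Cl2, −78 → −20 °C; rapid filtration through Et3N-treated silica
Reagents that add atoms: tert-butyldimethylsilyl trifluoromethanesulfonate, CC(C)(C)[Si](C)(C)OS(=O)(=O)C(F)(F)F
Why: Soft enolisation with silyl triflate and a non-nucleophilic amine gives the 2-silyloxydiene (silyl enol ether formation) by deprotonation of the methyl group, the only alpha position, faster than the hindered gamma hydrogen at C3, so the cis stereocentres are kept.

Step 12
Reactants: 18 silyloxydiene propiolate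
Product: 20 lactone of (2S,3S)-2-[3,4-bis(TBSO)phenyl]-7-(TBSO)-3-(hydroxymethyl)-2,3-dihydro-1-benzofuran-4-carboxylic acid (six-membered lactone bridging C3 and C4), via cyclohexadiene cycloadduct 19 (not isolated)
Conditions: BHT (cat.), PhMe (0.01 M), 130 °C, sealed tube; then DDQ (1.05 equiv), 23 °C, same flask
Reagents that add atoms: none
Why: In a thermal intramolecular Diels–Alder reaction the electron-rich 2-silyloxy-3-alkoxy diene (future C3a=C7a–C7=C6) adds suprafacially to the tethered alkynoate in a concerted, asynchronous [4+2] process that forms C3a–C4 and C5–C6, and DDQ then removes the doubly allylic hydrogens at C3a and C6 of the 1,4-cyclohexadiene 19 so that the enol silyl ether ends as the C7 aryl silyl ether. The closest known reaction type is the cycloaddition of 2-silyloxydienes with tethered alkynoates followed by dehydrogenation to phenol silyl ethers. Ring A closes by [4+2] union of the two diene termini with the alkyne, and the six-membered lactone closes in the same event because the CH2–O–C(=O) tether from C3, which occupies the outside (E) position of the diene terminus C3a, carries the acyl-bearing alkyne carbon onto C3a. The only new stereocentre, C3a in 19, is set by delivery of the alkyne from the face bearing the C3 tether and is erased on aromatisation, while C2 and C3 carry no acidic hydrogen at this stage and should stay cis. The step needs regiocontrol (acyl-bearing carbon to C3a, terminal carbon to C6), which the tether enforces and the 2-silyloxy group reinforces electronically, and chemoselective dehydrogenation, secured by one equivalent of DDQ at room temperature so that the C2–C3 bond is not dehydrogenated to a benzofuran.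

Step 13
Reactants: 20 tricyclic lactone
Product: 21 lactol of 20 (anomer mixture)
Conditions: iBu2AlH (1.1 equiv), CH2Cl2, −78 °C; aq potassium sodium tartrate
Reagents that add atoms: none
Why: Low-temperature hydride reduction of an aryl-conjugated six-membered lactone stops at the lactol because the aluminium hemiacetal persists until work-up.

Step 14
Reactants: 21 lactol
Product: 22 tert-butyl (E)-3-[(2S,3S)-2-[3,4-bis(TBSO)phenyl]-7-(TBSO)-3-(hydroxymethyl)-2,3-dihydro-1-benzofuran-4-yl]prop-2-enoate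
Conditions: Ph3P=CHCO2tBu, PhMe, 90 °C
Reagents that add atoms: tert-butyl 2-(triphenylphosphoranylidene)acetate, CC(C)(C)OC(=O)C=P(c1ccccc1)(c1ccccc1)c1ccccc1
Why: Wittig olefination of the open hydroxy aldehyde form of the lactol with a stabilised ylide gives the E cinnamate and frees the C3 carbinol under base-free conditions, the former lactone carbonyl carbon becoming the acrylate beta carbon.

Step 15
Reactants: 22 hydroxy acrylate
Product: 24 (2S,3R)-2-[3,4-bis(TBSO)phenyl]-4-[(E)-3-tert-butoxy-3-oxoprop-1-enyl]-7-(TBSO)-2,3-dihydro-1-benzofuran-3-carboxylic acid, via cis aldehyde 23 (not isolated)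
Conditions: TEMPO (0.2 equiv), PhI(OAc)2 (2.5 equiv), MeCN/CH2Cl2/H2O, 0 → 23 °C
Reagents that add atoms: water, O
Why: TEMPO/PhI(OAc)2 oxidation in aqueous acetonitrile takes the primary alcohol through the aldehyde hydrate to the acid in one weakly acidic, base-free operation, so the cis aldehyde has little opportunity to epimerise at C3 or to eliminate the C2 aryloxy group.

Step 16
Reactants: 25 shikimic acid
Product: 26 (3aR,7R,7aS)-7-hydroxy-2,2-dimethyl-3a,6,7,7a-tetrahydro-1,3-benzodioxole-5-carboxylic acid (3,4-O-isopropylideneshikimic acid)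
Conditions: 2,2-dimethoxypropane, TsOH·H2O (cat.), acetone, 23 °C, short reaction time
Reagents that add atoms: 2,2-dimethoxypropane, COC(C)(C)OC
Why: Acid-catalysed transketalisation selects the cis 3,4-diol for the five-membered acetonide and leaves the trans 5-hydroxyl free.

Step 17
Reactants: 26 acetonide acid
Product: 27 tert-butyl (3aR,7R,7aS)-7-hydroxy-2,2-dimethyl-3a,6,7,7a-tetrahydro-1,3-benzodioxole-5-carboxylate
Conditions: tert-butyl N,N'-diisopropylcarbamimidate, THF, 23 °C
Reagents that add atoms: tert-butyl N,N'-diisopropylcarbamimidate, CC(C)N=C(NC(C)C)OC(C)(C)C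
Why: The O-tert-butyl isourea is protonated only by the carboxylic acid, so isourea esterification gives the tert-butyl ester without touching the secondary alcohol or the acetonide.

Step 18
Reactants: 24 cis acid; 27 shikimate alcohol
Product: 28 tert-butyl (3aR,7R,7aS)-7-[(2S,3R)-2-[3,4-bis(TBSO)phenyl]-4-[(E)-3-tert-butoxy-3-oxoprop-1-enyl]-7-(TBSO)-2,3-dihydro-1-benzofuran-3-carbonyl]oxy-2,2-dimethyl-3a,6,7,7a-tetrahydro-1,3-benzodioxole-5-carboxylate
Conditions: DIC, 4-(dimethylamino)pyridinium p-toluenesulfonate (0.3 equiv), CH2Cl2, 0 → 23 °C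
Reagents that add atoms: none
Why: Carbodiimide esterification with the buffered DMAP salt (Steglich-type acyl transfer) acylates the free 5-hydroxyl while keeping free base, and thus ketene formation and epimerisation at C3, to a minimum.

Step 19
Reactants: 28 fully protected ester
Product: 29 triphenol of 28 (all three aryl TBS ethers removed; tert-butyl esters and acetonide retained)
Conditions: KHF2, MeOH/THF, 23 °C
Reagents that add atoms: none
Why: Bifluoride cleaves aryl silyl ethers selectively under weakly acidic conditions (fluoride-mediated desilylation), so the base-sensitive cis C3 ester, the acetonide and both tert-butyl esters should remain.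

Step 20
Reactants: 29 triphenol
Product: 30 (3R,4R,5R)-5-[(2S,3R)-4-[(E)-2-carboxyethenyl]-2-(3,4-dihydroxyphenyl)-7-hydroxy-2,3-dihydro-1-benzofuran-3-carbonyl]oxy-3,4-dihydroxycyclohex-1-ene-1-carboxylic acid (CNP0312618.1)
Conditions: TFA/CH2Cl2/H2O (10:10:1), iPr3SiH, 0 → 23 °C, short contact; reverse-phase purification
Reagents that add atoms: none
Why: Acidolysis cleaves both tert-butyl esters through the tert-butyl cation (trapped by the silane) and hydrolyses the acetonide, while the two remaining esters, the E alkene and the stereocentres are not labile to brief cold acid.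

**Compound list**

1 | 3,4-dihydroxybenzaldehyde | O=Cc1ccc(O)c(O)c1 | starting material
2 | 3,4-bis(TBSO)benzaldehyde | O=Cc1ccc(O[Si](C)(C)C(C)(C)C)c(O[Si](C)(C)C(C)(C)C)c1 | intermediate
3 | (S)-4-benzyloxazolidin-2-one | O=C1N[C@@H](Cc2ccccc2)CO1 | starting material
4 | pent-4-enoyl chloride | C=CCCC(=O)Cl | starting material
5 | (S)-4-benzyl-3-(pent-4-enoyl)oxazolidin-2-one | C=CCCC(=O)N1[C@@H](Cc2ccccc2)COC1=O | intermediate
6 | trimethylsilyl ether of aldol adduct 7 | C=CC[C@H]([C@H](O[Si](C)(C)C)c1ccc(O[Si](C)(C)C(C)(C)C)c(O[Si](C)(C)C(C)(C)C)c1)C(=O)N1[C@@H](Cc2ccccc2)COC1=O | intermediate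
7 | (S)-4-benzyl-3-[(2R)-2-[(S)-[3,4-bis(TBSO)phenyl](hydroxy)methyl]pent-4-enoyl]oxazolidin-2-one | C=CC[C@H]([C@H](O)c1ccc(O[Si](C)(C)C(C)(C)C)c(O[Si](C)(C)C(C)(C)C)c1)C(=O)N1[C@@H](Cc2ccccc2)COC1=O | intermediate
8 | (1S,2S)-1-[3,4-bis(TBSO)phenyl]-2-(prop-2-enyl)propane-1,3-diol | C=CC[C@@H](CO)[C@H](O)c1ccc(O[Si](C)(C)C(C)(C)C)c(O[Si](C)(C)C(C)(C)C)c1 | intermediate
9 | (1S,2S)-1-[3,4-bis(TBSO)phenyl]-2-(TESO-methyl)pent-4-en-1-ol | C=CC[C@@H](CO[Si](CC)(CC)CC)[C@H](O)c1ccc(O[Si](C)(C)C(C)(C)C)c(O[Si](C)(C)C(C)(C)C)c1 | intermediate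
10 | (4S,5S)-5-[3,4-bis(TBSO)phenyl]-4-(TESO-methyl)oxolan-2-ol | OC1C[C@@H](CO[Si](CC)(CC)CC)[C@@H](c2ccc(O[Si](C)(C)C(C)(C)C)c(O[Si](C)(C)C(C)(C)C)c2)O1 | intermediate
11 | (4S,5S)-5-[3,4-bis(TBSO)phenyl]-4-(TESO-methyl)oxolan-2-one | O=C1C[C@@H](CO[Si](CC)(CC)CC)[C@@H](c2ccc(O[Si](C)(C)C(C)(C)C)c(O[Si](C)(C)C(C)(C)C)c2)O1 | intermediate
12 | (2S,3S)-2-[3,4-bis(TBSO)phenyl]-3-(TESO-methyl)-2,3-dihydrofuran-5-yl diphenyl phosphate | O=P(Oc1ccccc1)(Oc1ccccc1)OC1=C[C@@H](CO[Si](CC)(CC)CC)[C@@H](c2ccc(O[Si](C)(C)C(C)(C)C)c(O[Si](C)(C)C(C)(C)C)c2)O1 | intermediate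
13 | (2S,3S)-2-[3,4-bis(TBSO)phenyl]-5-(1-ethoxyethenyl)-3-(TESO-methyl)-2,3-dihydrofuran | C=C(OCC)C1=C[C@@H](CO[Si](CC)(CC)CC)[C@@H](c2ccc(O[Si](C)(C)C(C)(C)C)c(O[Si](C)(C)C(C)(C)C)c2)O1 | intermediate
14 | 1-[(4S,5S)-5-[3,4-bis(TBSO)phenyl]-4-(TESO-methyl)-4,5-dihydrofuran-2-yl]ethanone | CC(=O)C1=C[C@@H](CO[Si](CC)(CC)CC)[C@@H](c2ccc(O[Si](C)(C)C(C)(C)C)c(O[Si](C)(C)C(C)(C)C)c2)O1 | intermediate
15 | 1-[(4S,5S)-5-[3,4-bis(TBSO)phenyl]-4-(hydroxymethyl)-4,5-dihydrofuran-2-yl]ethanone | CC(=O)C1=C[C@@H](CO)[C@@H](c2ccc(O[Si](C)(C)C(C)(C)C)c(O[Si](C)(C)C(C)(C)C)c2)O1 | intermediate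
16 | propiolic acid | C#CC(=O)O | starting material
17 | [(2S,3S)-5-acetyl-2-[3,4-bis(TBSO)phenyl]-2,3-dihydrofuran-3-yl]methyl prop-2-ynoate | C#CC(=O)OC[C@@H]1C=C(C(C)=O)O[C@@H]1c1ccc(O[Si](C)(C)C(C)(C)C)c(O[Si](C)(C)C(C)(C)C)c1 | intermediate
18 | [(2S,3S)-2-[3,4-bis(TBSO)phenyl]-5-[1-(TBSO)ethenyl]-2,3-dihydrofuran-3-yl]methyl prop-2-ynoate | C#CC(=O)OC[C@@H]1C=C(C(=C)O[Si](C)(C)C(C)(C)C)O[C@@H]1c1ccc(O[Si](C)(C)C(C)(C)C)c(O[Si](C)(C)C(C)(C)C)c1 | intermediate
19 | 1,4-cyclohexadiene cycloadduct (lactone closed, C3a sp3, C7 silyl enol ether) | O=C1OC[C@H]2[C@@H](c4ccc(O[Si](C)(C)C(C)(C)C)c(O[Si](C)(C)C(C)(C)C)c4)OC3=C(O[Si](C)(C)C(C)(C)C)CC=C1[C@H]32 | intermediate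
20 | lactone of (2S,3S)-2-[3,4-bis(TBSO)phenyl]-7-(TBSO)-3-(hydroxymethyl)-2,3-dihydro-1-benzofuran-4-carboxylic acid | O=C1OC[C@H]2[C@@H](c4ccc(O[Si](C)(C)C(C)(C)C)c(O[Si](C)(C)C(C)(C)C)c4)Oc3c(O[Si](C)(C)C(C)(C)C)ccc1c32 | intermediate
21 | lactol of 20 | OC1OC[C@H]2[C@@H](c4ccc(O[Si](C)(C)C(C)(C)C)c(O[Si](C)(C)C(C)(C)C)c4)Oc3c(O[Si](C)(C)C(C)(C)C)ccc1c32 | intermediate
22 | tert-butyl (E)-3-[(2S,3S)-2-[3,4-bis(TBSO)phenyl]-7-(TBSO)-3-(hydroxymethyl)-2,3-dihydro-1-benzofuran-4-yl]prop-2-enoate | CC(C)(C)OC(=O)/C=C/c1ccc(O[Si](C)(C)C(C)(C)C)c2c1[C@@H](CO)[C@@H](c1ccc(O[Si](C)(C)C(C)(C)C)c(O[Si](C)(C)C(C)(C)C)c1)O2 | intermediate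
23 | tert-butyl (E)-3-[(2S,3R)-2-[3,4-bis(TBSO)phenyl]-7-(TBSO)-3-formyl-2,3-dihydro-1-benzofuran-4-yl]prop-2-enoate | CC(C)(C)OC(=O)/C=C/c1ccc(O[Si](C)(C)C(C)(C)C)c2c1[C@@H](C=O)[C@@H](c1ccc(O[Si](C)(C)C(C)(C)C)c(O[Si](C)(C)C(C)(C)C)c1)O2 | intermediate
24 | (2S,3R)-2-[3,4-bis(TBSO)phenyl]-4-[(E)-3-tert-butoxy-3-oxoprop-1-enyl]-7-(TBSO)-2,3-dihydro-1-benzofuran-3-carboxylic acid | CC(C)(C)OC(=O)/C=C/c1ccc(O[Si](C)(C)C(C)(C)C)c2c1[C@@H](C(=O)O)[C@@H](c1ccc(O[Si](C)(C)C(C)(C)C)c(O[Si](C)(C)C(C)(C)C)c1)O2 | intermediate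
25 | shikimic acid | O[C@@H]1CC(C(=O)O)=C[C@@H](O)[C@H]1O | starting material
26 | (3aR,7R,7aS)-7-hydroxy-2,2-dimethyl-3a,6,7,7a-tetrahydro-1,3-benzodioxole-5-carboxylic acid | O[C@@H]1CC(C(=O)O)=C[C@H]2OC(C)(C)O[C@@H]12 | intermediate
27 | tert-butyl (3aR,7R,7aS)-7-hydroxy-2,2-dimethyl-3a,6,7,7a-tetrahydro-1,3-benzodioxole-5-carboxylate | O[C@@H]1CC(C(=O)OC(C)(C)C)=C[C@H]2OC(C)(C)O[C@@H]12 | intermediate
28 | fully protected ester of acid 24 with O7 of 27 (shikimate O5) | CC(C)(C)OC(=O)/C=C/c1ccc(O[Si](C)(C)C(C)(C)C)c2c1[C@@H](C(=O)O[C@@H]1CC(C(=O)OC(C)(C)C)=C[C@H]3OC(C)(C)O[C@@H]13)[C@@H](c1ccc(O[Si](C)(C)C(C)(C)C)c(O[Si](C)(C)C(C)(C)C)c1)O2 | intermediate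
29 | triphenol di-tert-butyl ester acetonide | CC(C)(C)OC(=O)/C=C/c1ccc(O)c2c1[C@@H](C(=O)O[C@@H]1CC(C(=O)OC(C)(C)C)=C[C@H]3OC(C)(C)O[C@@H]13)[C@@H](c1ccc(O)c(O)c1)O2 | intermediate
30 | (3R,4R,5R)-5-[(2S,3R)-4-[(E)-2-carboxyethenyl]-2-(3,4-dihydroxyphenyl)-7-hydroxy-2,3-dihydro-1-benzofuran-3-carbonyl]oxy-3,4-dihydroxycyclohex-1-ene-1-carboxylic acid | O=C(O)/C=C/c1ccc(O)c2c1[C@@H](C(=O)O[C@@H]1CC(C(=O)O)=C[C@@H](O)[C@H]1O)[C@@H](c1ccc(O)c(O)c1)O2 | target

**Step count and risks**

Total steps: 20. Longest linear sequence: 17 steps (steps 1, 3 to 15, 18 to 20, from 3,4-dihydroxybenzaldehyde); step 2 and steps 16 to 17 are side branches.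

Steps most likely to fail:

1. Step 12. The acyclic propiolate ester must reach its disfavoured s-cis ester geometry before the six-membered lactone can close, so the cycloaddition may be outrun by thermal decomposition or hydrolysis of the dienol silyl ether; over-oxidation by DDQ is the second hazard. The fallback gives up the tether and sets out from 15. TBSOTf (2.5 equiv) and Et3N silylate both the alcohol and the ketone to give the doubly silylated dienol ether F1. An intermolecular Diels–Alder reaction with methyl propiolate (PhMe, 80 to 110 °C) follows, in which the 2-silyloxy group and the alkyl substitution at C3a are both expected to send the ester-bearing carbon to C3a; it gives the cyclohexadiene ester F2, which DDQ aromatises to the methyl benzofuran-4-carboxylate F3. Camphorsulfonic acid in MeOH removes the primary silyl ether to give the hydroxy ester F4, which lactonises on warming with TsOH in PhMe. The route is rejoined at 20.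

2. Step 18. The activated alpha-aryl acid may enolise or form a ketene, which would erode the cis configuration at C3, and acylation of the hindered secondary alcohol may be slow enough for this to matter. The fallback never activates the acid and sets out from 27 and 24. Mitsunobu reaction of 27 with 4-nitrobenzoic acid (PPh3, DIAD, THF) inverts C7 of the benzodioxole (shikimate C5) to give the inverted 4-nitrobenzoate F5. K2CO3 in MeOH releases the 5-epi alcohol F6. A second Mitsunobu reaction of F6 with acid 24, in which the carboxylate is only a nucleophile, inverts that centre back. The route is rejoined at 28.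

3. Step 8. The strained five-membered ketene acetal phosphate may hydrolyse or ring-open during formation, handling or oxidative addition. The fallback sets out from 11 and uses carbonyl addition instead of cross-coupling. (1-Ethoxyvinyl)lithium (from ethyl vinyl ether and t-BuLi, THF, −78 °C) adds once to the lactone to give the ethoxyvinyl lactol F7. MsCl and Et3N dehydrate F7 to the ring enol ether, which is compound 13. The aqueous HCl treatment of step 9 then delivers 15, where the route is rejoined.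

**Further compounds**

F1 | step 12 | (2S,3S)-2-[3,4-bis(TBSO)phenyl]-3-(TBSO-methyl)-5-[1-(TBSO)ethenyl]-2,3-dihydrofuran | C=C(O[Si](C)(C)C(C)(C)C)C1=C[C@@H](CO[Si](C)(C)C(C)(C)C)[C@@H](c2ccc(O[Si](C)(C)C(C)(C)C)c(O[Si](C)(C)C(C)(C)C)c2)O1
F2 | step 12 | methyl (2S,3S)-2-[3,4-bis(TBSO)phenyl]-7-(TBSO)-3-(TBSO-methyl)-2,3,3a,6-tetrahydro-1-benzofuran-4-carboxylate | COC(=O)C1=CCC(O[Si](C)(C)C(C)(C)C)=C2O[C@H](c3ccc(O[Si](C)(C)C(C)(C)C)c(O[Si](C)(C)C(C)(C)C)c3)[C@H](CO[Si](C)(C)C(C)(C)C)C12
F3 | step 12 | methyl (2S,3S)-2-[3,4-bis(TBSO)phenyl]-7-(TBSO)-3-(TBSO-methyl)-2,3-dihydro-1-benzofuran-4-carboxylate | COC(=O)c1ccc(O[Si](C)(C)C(C)(C)C)c2c1[C@@H](CO[Si](C)(C)C(C)(C)C)[C@@H](c1ccc(O[Si](C)(C)C(C)(C)C)c(O[Si](C)(C)C(C)(C)C)c1)O2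
F4 | step 12 | methyl (2S,3S)-2-[3,4-bis(TBSO)phenyl]-7-(TBSO)-3-(hydroxymethyl)-2,3-dihydro-1-benzofuran-4-carboxylate | COC(=O)c1ccc(O[Si](C)(C)C(C)(C)C)c2c1[C@@H](CO)[C@@H](c1ccc(O[Si](C)(C)C(C)(C)C)c(O[Si](C)(C)C(C)(C)C)c1)O2
F5 | step 18 | tert-butyl (3aR,7S,7aS)-2,2-dimethyl-7-(4-nitrobenzoyloxy)-3a,6,7,7a-tetrahydro-1,3-benzodioxole-5-carboxylate | O=C(O[C@H]1CC(C(=O)OC(C)(C)C)=C[C@H]2OC(C)(C)O[C@@H]12)c1ccc(cc1)[N+](=O)[O-]
F6 | step 18 | tert-butyl (3aR,7S,7aS)-7-hydroxy-2,2-dimethyl-3a,6,7,7a-tetrahydro-1,3-benzodioxole-5-carboxylate | O[C@H]1CC(C(=O)OC(C)(C)C)=C[C@H]2OC(C)(C)O[C@@H]12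
F7 | step 8 | (4S,5S)-5-[3,4-bis(TBSO)phenyl]-2-(1-ethoxyethenyl)-4-(TESO-methyl)oxolan-2-ol | C=C(OCC)C1(O)C[C@@H](CO[Si](CC)(CC)CC)[C@@H](c2ccc(O[Si](C)(C)C(C)(C)C)c(O[Si](C)(C)C(C)(C)C)c2)O1
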